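Set the amber and green runs side by side: they share c(starting material) at 0.050 M, but enzyme stands at 0.01 mol% against 0.04 mol%.

| flask | starting material | second substrate | free enzyme | remark | time |
|---|---|---|---|---|---|
| amber | 0.050 M | 0.90 equiv | 0.01 mol% | run made earlier |  |
| green | 0.050 M | 0.90 equiv | 0.04 mol% | run made earlier |  |
| red | 0.075 M | 0.90 equiv | 0.02 mol% | run made earlier |  |
| west | 0.050 M | 0.900 equiv | 0.02 mol% |  | 1.5 h |
| north | 0.050 M | 0.900 equiv | 0.02 mol% |  | 3.0 h |

- which of the two ends with the higher amount of target, in percent of the starting material charged ("neither" if they lie within 2 percentage points) (west / north / neither)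
- target at the end, in percent of the starting material charged, west
- target at the end, in percent of the starting material charged, north



amber run (percent of the starting material charged)

| time / h | target / % | starting material / % |
|---|---|---|
| 0.667 | 8.5 | 81.3 |
| 1.33 | 17.2 | 65.3 |
| 2.00 | 24.0 | 52.7 |
| 3.00 | 35.4 | 39.2 |
| 4.00 | 43.8 | 28.2 |

green run (percent of the starting material charged)

| time / h | target / % | starting material / % |
|---|---|---|
| 0.667 | 18.0 | 71.3 |
| 1.33 | 36.7 | 48.6 |
| 2.00 | 53.8 | 31.0 |
| 3.00 | 68.8 | 15.3 |
| 4.00 | 72.6 | 10.9 |

red run (percent of the starting material charged)

| time / h | target / % | starting material / % |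
|---|---|---|
| 0.667 | 11.5 | 73.5 |
| 1.33 | 22.4 | 55.4 |
| 2.00 | 31.7 | 41.3 |
| 3.00 | 45.8 | 25.1 |
| 4.00 | 55.9 | 15.6 |

Every earlier reading carried a scatter of 0.5 percentage points. West and north are one recipe stopped at two times, so I read the amber and green tables column against column for a single curve; the red run differed from them in c(starting material), at 0.075 M, as well as in enzyme, so I left it out of this comparison. At 1.33 h green's target stood at 36.7% and amber's at 17.2%, a ratio of 2.13 for 4.00 times the enzyme. The root of that ratio, 1.46, I called the doubling factor: how many times more target one doubling of enzyme gave at a fixed time, with c(starting material) and equivalents held.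

Further down the columns the ratio fell to 1.94 at 3.00 h, and green gained 3.8 points in its last hour, less than amber's 8.4 points, so I kept the early row.

West and north carry twice amber's enzyme. Amber ran nearly straight up to 1.33 h, so I scaled that reading to 1.5 h and applied the factor, which gave 28.3% for west; amber's 35.4% at 3.0 h gave 51.7% for north.

The forecast, reasoning that “Four times the enzyme gives only about twice the rate”, put west at 27.5% (24.5% to 30.5%) and north at 49.5% (45% to 54%), with north higher; my north stood 2.2 points above its figure.

The flask gave 28.4% in west and 51.6% in north, so north ended higher, inside both ranges.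

    2 second complex ⇌ resting dimer, settled at all times (K = 6.90 × 10⁶ /M)
    starting material + free enzyme ⇌ first complex (K = 22.3 /M, k = 1.33 × 10⁵ /M/min)
    starting material + second substrate → uncatalysed product (k = 0.0737 /M/min)
    second substrate + loaded enzyme ⇌ second complex (K = 63.0 /M, k = 20800 /M/s)
    first complex ⇌ loaded enzyme + first product (K = 0.0257 M, k = 186 /min)
    second complex → free enzyme + target (k = 225 /min)

North over amber at 3.0 h came to 1.46, beside the factor's 1.46. North had not come to rest: it still held, unbound, 27% of its starting material and 19% of its second substrate, the limiting reagent. At ten times the time, 30.0 h, target stood at 68.0% with second substrate at 0%, a further 16 points; west at 15.0 h reached the same 68.0%, a further 40 points.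

For north's recipe at 0.05 mol% enzyme, the factor carried from amber's 3.0 h reading gave 85.3%. That flask gave 72.2%, 13 points lower, with 3.4% of its second substrate left.

The runs come from a simulation with constants of no real substance, and the scatter is random.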